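Every molecule of starting material has to end somewhere, so I began by subtracting from the charge what the readings show, and asked what odds the remainder left.

| setting | blue | teal | red | Tuesday's | Sunday's | Wednesday's | Monday's |
|---|---|---|---|---|---|---|---|
| starting material | 0.065 M | 0.065 M | 0.065 M | 0.065 M | 0.065 M | 0.065 M (fed, over 2.0 h) | 0.065 M |
| first nucleophile | 0.117 M | 0.059 M | 0.088 M | 0.117 M (fed, over 2.0 h) | 0.117 M (fed, over 2.0 h) | 0.117 M | 0.117 M (fed, over 12 min) |
| second nucleophile | 0.0715 M | 0.0715 M | 0.0715 M | 0.0715 M | 0.0715 M | 0.0715 M | 0.0715 M |
| temperature | −10 °C | 5 °C | −10 °C | 5 °C |  | 5 °C | 5 °C |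
| remark | run made earlier | run made earlier | run made earlier | all else is in the flask from the start; the feed brings no volume worth counting | the addition at −15 °C, then warmed to 5 °C; the feed brings no volume worth counting | all else is in the flask from the start; the feed brings no volume worth counting | all else is in the flask from the start; the feed brings no volume worth counting |
| time |  |  |  | 2.5 h | 2.5 h | 2.5 h | 2.5 h |

| run | time / h | other capture product / % | target / % |
|---|---|---|---|
| blue | 0.250 | 13.5 | 10.3 |
| blue | 0.500 | 18.9 | 14.1 |
| blue | 1.33 | 22.4 | 17.7 |
| blue | 3.00 | 23.2 | 18.6 |
| teal | 0.833 | 19.2 | 9.8 |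
| teal | 1.50 | 20.2 | 9.9 |
| teal | 2.50 | 19.8 | 9.2 |
| teal | 3.00 | 19.1 | 9.7 |
| red | 0.833 | 23.2 | 13.8 |
| red | 2.00 | 24.8 | 14.3 |
| red | 4.00 | 24.5 | 15.2 |
| red | 6.00 | 24.6 | 15.2 |

(readings scatter by 0.5 percentage points)



- the flask with the highest amount of other capture product, in percent of the starting material charged ("all alike" if they lie within 1.5 percentage points) (Tuesday's / Sunday's / Wednesday's / Monday's / all alike)
- final other capture product, as a percentage of the starting material charged, in Tuesday's
- final other capture product, as a percentage of the starting material charged, in Sunday's
- final other capture product, as a percentage of the starting material charged, in Wednesday's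
- final other capture product, as a percentage of the starting material charged, in Monday's

In the teal run at 5 °C the readings stood level from 0.833 h on, averaging 19.6% of other capture product and 9.65% of target, so other capture product held odds of 0.277 against the unseen routes. Dividing by 0.0715 M of second nucleophile gave 3.87 M⁻¹, the capture odds, a selectivity factor: other capture product against unseen routes, per molar of second nucleophile.

Does first nucleophile disturb these odds? At −10 °C the last blue reading gave 0.399 and the last red reading 0.409, although red held 0.088 M of first nucleophile and blue 0.117 M, so I needed to know just how much target each flask makes.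

How much is that? The rise of the blue run reads as a rate constant of 3.37 h⁻¹, a half-life of 0.206 h, shorter than the slow feed of 2.0 h. So I set target near zero in Tuesday's and reckoned other capture product there at 21.7%, with Monday's slightly lower. For Sunday's, added in the cold, the blue odds gave 28.5%, higher than Tuesday's, so I chose Sunday's. Every earlier run had its starting material charged at once, so my own reckoning stopped short of Wednesday's, where it is fed, and there it differs from the forecast, which gives that flask a number.

The forecast named Sunday's, with 21.4%, 29.5%, 18% and 20.2% for Tuesday's, Sunday's, Wednesday's and Monday's, holding that “warmth favours loss”.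

The flasks gave 22.1%, 30.4%, 23.3% and 20.9% in that order, so Sunday's led.

    starting material → intermediate (k = 0.330 min⁻¹, Ea = 83.0 kJ mol⁻¹)
    first nucleophile + intermediate → target (k = 260 M⁻¹ min⁻¹, Ea = 45.0 kJ mol⁻¹)
    second nucleophile + intermediate → other capture product (k = 440 M⁻¹ min⁻¹, Ea = 35.0 kJ mol⁻¹)
    2 starting material → homo dimer (k = 2.40 M⁻¹ min⁻¹, Ea = 62.0 kJ mol⁻¹)
    intermediate → solvolysis product (k = 61.0 min⁻¹, Ea = 75.0 kJ mol⁻¹)
    (constants at 5 °C)

Wednesday's stood 5.3 percentage points above the forecast, and its homo dimer, counted as the starting material it holds, was 2.22% against 29.6% in Tuesday's. Monday's, with its starting material charged at once, showed odds of 0.281 against the 0.277 from the teal run. The neighbour of Monday's with 0.018 M of second nucleophile had reckoned odds of 0.0696, which with its 5.48% of target means 6.15% of other capture product, and that flask gave 6.62%.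

All runs stem from a simulated flask with constants of no real substance, and the scatter is random.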